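**Plan**

1. Numbering: pyranone O1, C2 (C=O), C3–C6; C7 is the chain carbon on C3; butyrolactone O1′, C2′ (C=O), C3′, C4′ (bonded to C6), C5′. Retrosynthesis opens the butyrolactone (C5′–O bond, C2′ back to a vinyl carbon), then the pyranone O1–C2 bond (back to a Z-2-ene-1,5-diol), then cuts C3–C7 and C4–C5 together.
2. Enabling feature: C2–C3–C4 of the pyranone is a three-carbon unit with the chain on C3, hydrogen on C4, and C2 cis to C5 across C3=C4. This is the pattern left by propargyl alcohol after alkoxide-directed anti-carbomagnesiation and C-alkylation of the metalated terminus.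
3. Forward: dihydro-β-ionone (cyclohexene ring already present) gives homoallyl Grignard 8; cis-4-(benzyloxy)but-2-en-1-ol gives epoxide 16; 8, propargyl alcohol and 16 are joined in one flask to the acyclic enediol 20. The pyranone closes next (step 11) and the butyrolactone last (step 14).
4. Stereochemistry: C6 and C4′ come from a Sharpless epoxidation (L-(+)-tartrate) and SN2 inversion in the vinyl opening. The Z C3=C4 geometry comes from the magnesium chelate and the E chain alkene from syn methylalumination.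

Key step: step 10

Remark: Grignard reagent 8 is prepared and titrated as a solution in a step of its own and used at once; reagent amounts are indicative.

**Route**

Step 1
Reactants: 1 dihydro-β-ionone
Product: 3 alkyne 2-(but-3-yn-1-yl)-1,3,3-trimethylcyclohex-1-ene, via enol phosphate 2 (not isolated)
Conditions: LiN(iPr)2 (LDA, 1.05 equiv), THF, −78 °C; ClP(O)(OEt)2, −78 °C → rt; then LDA (2.3 equiv), −78 °C → rt; H2O
Reagents that add atoms: none
Why: Kinetic deprotonation at the methyl group, O-phosphorylation and base-induced elimination of diethyl phosphate from enol phosphate 2 (the standard methyl ketone to terminal alkyne conversion) should give 3, the tetrasubstituted ring alkene being inert to amide base.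

Step 2
Reactants: 3 alkyne
Product: 6 (3E)-4-methyl-6-(2,6,6-trimethylcyclohex-1-en-1-yl)hex-3-en-1-ol, via alkenyldimethylalane 4 (not isolated), via lithium alkenylalanate 5 (not isolated)
Conditions: Me3Al (2 equiv), Cp2ZrCl2 (0.2 equiv), CH2Cl2, 0 °C → rt; volatiles removed; n-BuLi (1 equiv), THF/hexane, −78 °C; ethylene oxide (3 equiv), −78 °C → rt; aqueous work-up
Reagents that add atoms: trimethylaluminium, C[Al](C)C; ethylene oxide, C1CO1
Why: Zirconium-catalysed methylalumination (Negishi carboalumination) adds methyl and aluminium syn across the terminal alkyne with aluminium on the terminal carbon, and the derived alanate opens ethylene oxide with retention, so the E trisubstituted alkene is fixed here while the tetrasubstituted ring alkene does not react.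

Step 3
Reactants: 6 homoallylic alcohol
Product: 7 2-[(3E)-6-bromo-3-methylhex-3-en-1-yl]-1,3,3-trimethylcyclohex-1-ene
Conditions: CBr4, PPh3, CH2Cl2, 0 °C
Reagents that add atoms: carbon tetrabromide, BrC(Br)(Br)Br
Why: The Appel reaction converts the primary alcohol into the bromide under neutral conditions that leave both alkenes untouched.

Step 4
Reactants: 7 homoallylic bromide
Product: 8 [(3E)-4-methyl-6-(2,6,6-trimethylcyclohex-1-en-1-yl)hex-3-en-1-yl]magnesium bromide
Conditions: Mg turnings (activated with a trace of 1,2-dibromoethane), Et2O, gentle reflux → rt; titrated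
Reagents that add atoms: magnesium, [Mg]
Why: Insertion of magnesium into a primary homoallylic bromide is routine Grignard formation, and homoallylic reagents with a trisubstituted alkene keep their geometry at or below room temperature.

Step 5
Reactants: 9 cis-4-(benzyloxy)but-2-en-1-ol
Product: 10 [(2S,3R)-3-[(benzyloxy)methyl]oxiran-2-yl]methanol
Conditions: Ti(OiPr)4 (0.2 equiv), L-(+)-diethyl tartrate (0.25 equiv), t-BuOOH (2 equiv, anhydrous), 4 Å molecular sieves, CH2Cl2, −20 °C
Reagents that add atoms: tert-butyl hydroperoxide, CC(C)(C)OO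
Why: Sharpless asymmetric epoxidation with the L-(+)-tartrate ligand delivers oxygen to the alkene face that gives the (2S,3R)-cis-epoxy alcohol, so both stereocentres of the target are set here by the catalyst (C3 becomes C6 unchanged, C2 becomes C4′ after inversion in step 6).

Step 6
Reactants: 10 epoxy alcohol; 11 vinylmagnesium bromide
Product: 12 (2R,3S)-4-(benzyloxy)-2-ethenylbutane-1,3-diol
Conditions: 11 (3 equiv), CuI (0.1 equiv), THF, −30 → −10 °C; aq. NH4Cl
Reagents that add atoms: none
Why: Copper-catalysed Grignard opening of a 2,3-epoxy alcohol alkoxide takes place by SN2 attack at C2 with inversion, as is usual for cuprate-type reagents, giving the 2-vinyl-1,3-diol; any 1,2-diol from attack at C3 would be removed by chromatography or by periodate cleavage.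

Step 7
Reactants: 12 diol
Product: 13 (2S,3R)-1-(benzyloxy)-3-{[(tert-butyldimethylsilyl)oxy]methyl}pent-4-en-2-ol
Conditions: TBSCl (1.05 equiv), imidazole, CH2Cl2, −20 → 0 °C
Reagents that add atoms: tert-butyldimethylsilyl chloride, CC(C)(C)[Si](C)(C)Cl
Why: Silylation with a bulky chlorosilane at low temperature is selective for the primary over the hindered secondary hydroxyl.

Step 8
Reactants: 13 benzyl ether
Product: 14 (2S,3R)-3-{[(tert-butyldimethylsilyl)oxy]methyl}pent-4-ene-1,2-diol
Conditions: lithium 4,4′-di-tert-butylbiphenylide (LiDBB, excess), THF, −78 °C; aq. NH4Cl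
Reagents that add atoms: none
Why: Single-electron reductive cleavage of the benzyl ether by the lithium arenide leaves the isolated terminal alkene and the silyl ether intact, which hydrogenolysis would not.

Step 9
Reactants: 14 diol
Product: 16 (2S)-2-[(2R)-1-[(tert-butyldimethylsilyl)oxy]but-3-en-2-yl]oxirane, via primary tosylate 15 (not isolated)
Conditions: TsCl (1.05 equiv), Et3N, Bu2SnO (2 mol%), CH2Cl2, 0 °C → rt; then K2CO3, MeOH, rt
Reagents that add atoms: none
Why: Tin-catalysed selective sulfonylation of the primary hydroxyl followed by Williamson-type 3-exo-tet closure under mild carbonate conditions gives the terminal epoxide without breaking the C–O bond of the stereocentre, so its configuration is retained.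

Step 10
Reactants: 17 prop-2-yn-1-ol; 8 Grignard reagent; 16 epoxide
Product: 20 (2Z,5R,6R)-6-{[(tert-butyldimethylsilyl)oxy]methyl}-2-[(3E)-4-methyl-6-(2,6,6-trimethylcyclohex-1-en-1-yl)hex-3-en-1-yl]octa-2,7-diene-1,5-diol, via bromomagnesium prop-2-yn-1-olate 18 (not isolated), via oxamagnesacycle 19 (not isolated)
Conditions: 17, EtMgBr (1.0 equiv), THF, −20 °C; CuI (10 mol%), then 8 (1.05 equiv, Et2O), 0 °C → rt; then 16 (0.8 equiv), −30 °C → rt; aq. NH4Cl
Reagents that add atoms: none
Why: Proposed new method: the magnesium alkoxide 18 directs CuI-catalysed anti-addition of the C7–Mg bond of 8 across the alkyne, C7 going to the internal carbon (pyranone C3) and magnesium to the terminal carbon (C4), where it is held cis to the CH2O group in the five-membered oxamagnesacycle 19; this alkenylmagnesium, relayed through a catalytic alkenylcopper, then opens the monosubstituted epoxide 16 at its CH2 carbon (C5) by SN2 attack with retention of alkene geometry. The closest known reaction types are the CuI-catalysed carbomagnesiation of propargyl alcohol with trapping of the cyclic alkenylmagnesium by iodine, allyl halides or carbonyl compounds, and the copper-catalysed opening of terminal epoxides by alkenyl Grignard reagents; their combination in one flask is the new element. No ring of the target closes and no stereocentre is formed: C6 and C4′ arrive in 16 and are untouched because only the unsubstituted epoxide carbon reacts. The step needs Z geometry at C3=C4 (secured by the chelate, which holds C2 and the metalated C4 on the same side), the alkyl group on the internal alkyne carbon (secured by alkoxide direction) and attack at the terminal epoxide carbon (secured by sterics). It also needs 8 to be consumed before 16 is added, so 8 is titrated, the carbomagnesiation is run to completion and 16 is the limiting component.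

Step 11
Reactants: 20 enediol
Product: 23 (6R)-6-[(2R)-1-[(tert-butyldimethylsilyl)oxy]but-3-en-2-yl]-3-[(3E)-4-methyl-6-(2,6,6-trimethylcyclohex-1-en-1-yl)hex-3-en-1-yl]-5,6-dihydro-2H-pyran-2-one, via Z-hydroxy enal 21 (not isolated), via lactol 22 (not isolated)
Conditions: activated MnO2 (excess), CH2Cl2, rt
Reagents that add atoms: none
Why: MnO2 oxidises only the allylic primary alcohol, the Z-enal 21 is trapped by the secondary hydroxyl as the allylic lactol 22, and MnO2 oxidises this further (oxidative lactonisation of a Z-2-ene-1,5-diol), closing the pyranone at O1–C2 with the C6 configuration untouched.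

Step 12
Reactants: 23 vinyl lactone
Product: 25 (6R)-6-[(2R)-1-[(tert-butyldimethylsilyl)oxy]-4-hydroxybutan-2-yl]-3-[(3E)-4-methyl-6-(2,6,6-trimethylcyclohex-1-en-1-yl)hex-3-en-1-yl]-5,6-dihydro-2H-pyran-2-one, via B-alkyl-9-BBN adduct 24 (not isolated)
Conditions: 9-BBN (1.5 equiv), THF, 0 °C → rt; then NaBO3·4H2O, THF/H2O, rt
Reagents that add atoms: sodium perborate (used as NaBO3·4H2O), [Na+].[Na+].O[B-]1(O)OO[B-](O)(O)OO1
Why: Hydroboration–oxidation with 9-BBN is anti-Markovnikov and far faster at the monosubstituted alkene than at the tri- and tetrasubstituted alkenes or the lactone carbonyl, and the mild perborate oxidation spares the conjugated lactone.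

Step 13
Reactants: 25 primary alcohol
Product: 26 (3R)-4-[(tert-butyldimethylsilyl)oxy]-3-[(2R)-5-[(3E)-4-methyl-6-(2,6,6-trimethylcyclohex-1-en-1-yl)hex-3-en-1-yl]-6-oxo-3,6-dihydro-2H-pyran-2-yl]butanoic acid
Conditions: TEMPO (0.2 equiv), PhI(OAc)2 (2.5 equiv), MeCN/H2O (1:1), rt
Reagents that add atoms: water, O
Why: Nitroxyl-catalysed oxidation with a hypervalent iodine co-oxidant in aqueous acetonitrile takes the primary alcohol through the aldehyde hydrate to the carboxylic acid without affecting alkenes, silyl ether or lactone.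

Step 14
Reactants: 26 silyloxy acid
Product: 28 (6R)-3-[(3E)-4-methyl-6-(2,6,6-trimethylcyclohex-1-en-1-yl)hex-3-en-1-yl]-6-[(3R)-5-oxooxolan-3-yl]-5,6-dihydro-2H-pyran-2-one (CNP0207009.2), via hydroxy acid 27 (not isolated)
Conditions: 48% aq. HF/MeCN (1:19), 0 °C → rt
Reagents that add atoms: none
Why: Acidic fluoride cleavage of the primary silyl ether frees the γ-hydroxy acid 27, which lactonises spontaneously (5-exo-trig acyl substitution) to the butyrolactone without touching either stereocentre.

**Compound list**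

1 | dihydro-β-ionone, 4-(2,6,6-trimethylcyclohex-1-en-1-yl)butan-2-one | CC(=O)CCC1=C(C)CCCC1(C)C | starting material
2 | diethyl 4-(2,6,6-trimethylcyclohex-1-en-1-yl)but-1-en-2-yl phosphate | C=C(CCC1=C(C)CCCC1(C)C)OP(=O)(OCC)OCC | intermediate (not isolated)
3 | 2-(but-3-yn-1-yl)-1,3,3-trimethylcyclohex-1-ene | C#CCCC1=C(C)CCCC1(C)C | intermediate
4 | dimethyl[(1E)-2-methyl-4-(2,6,6-trimethylcyclohex-1-en-1-yl)but-1-en-1-yl]alumane | C[Al](C)/C=C(C)/CCC1=C(C)CCCC1(C)C | intermediate (not isolated)
5 | lithium butyl(dimethyl)[(1E)-2-methyl-4-(2,6,6-trimethylcyclohex-1-en-1-yl)but-1-en-1-yl]aluminate | [Li+].CCCC[Al-](C)(C)/C=C(C)/CCC1=C(C)CCCC1(C)C | intermediate (not isolated)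
6 | (3E)-4-methyl-6-(2,6,6-trimethylcyclohex-1-en-1-yl)hex-3-en-1-ol | OCC/C=C(C)/CCC1=C(C)CCCC1(C)C | intermediate
7 | 2-[(3E)-6-bromo-3-methylhex-3-en-1-yl]-1,3,3-trimethylcyclohex-1-ene | BrCC/C=C(C)/CCC1=C(C)CCCC1(C)C | intermediate
8 | [(3E)-4-methyl-6-(2,6,6-trimethylcyclohex-1-en-1-yl)hex-3-en-1-yl]magnesium bromide | Br[Mg]CC/C=C(C)/CCC1=C(C)CCCC1(C)C | intermediate
9 | cis-4-(benzyloxy)but-2-en-1-ol | OC/C=C\COCc1ccccc1 | starting material
10 | [(2S,3R)-3-[(benzyloxy)methyl]oxiran-2-yl]methanol | c1ccccc1COC[C@H]1O[C@H]1CO | intermediate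
11 | vinylmagnesium bromide | C=C[Mg]Br | starting material
12 | (2R,3S)-4-(benzyloxy)-2-ethenylbutane-1,3-diol | c1ccccc1COC[C@@H](O)[C@H](C=C)CO | intermediate
13 | (2S,3R)-1-(benzyloxy)-3-{[(tert-butyldimethylsilyl)oxy]methyl}pent-4-en-2-ol | c1ccccc1COC[C@@H](O)[C@H](C=C)CO[Si](C)(C)C(C)(C)C | intermediate
14 | (2S,3R)-3-{[(tert-butyldimethylsilyl)oxy]methyl}pent-4-ene-1,2-diol | OC[C@@H](O)[C@H](C=C)CO[Si](C)(C)C(C)(C)C | intermediate
15 | (2S,3R)-3-{[(tert-butyldimethylsilyl)oxy]methyl}-2-hydroxypent-4-en-1-yl 4-methylbenzenesulfonate | Cc1ccc(cc1)S(=O)(=O)OC[C@@H](O)[C@H](C=C)CO[Si](C)(C)C(C)(C)C | intermediate (not isolated)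
16 | (2S)-2-[(2R)-1-[(tert-butyldimethylsilyl)oxy]but-3-en-2-yl]oxirane | C1O[C@H]1[C@H](C=C)CO[Si](C)(C)C(C)(C)C | intermediate
17 | prop-2-yn-1-ol | C#CCO | starting material
18 | bromomagnesium prop-2-yn-1-olate | C#CCO[Mg]Br | intermediate (not isolated)
19 | 4-[(3E)-4-methyl-6-(2,6,6-trimethylcyclohex-1-en-1-yl)hex-3-en-1-yl]-2,5-dihydro-1,2-oxamagnesole (cyclic alkenylmagnesium alkoxide) | C1(CC/C=C(C)/CCC2=C(C)CCCC2(C)C)=C[Mg]OC1 | intermediate (not isolated)
20 | (2Z,5R,6R)-6-{[(tert-butyldimethylsilyl)oxy]methyl}-2-[(3E)-4-methyl-6-(2,6,6-trimethylcyclohex-1-en-1-yl)hex-3-en-1-yl]octa-2,7-diene-1,5-diol | OC/C(CC/C=C(C)/CCC1=C(C)CCCC1(C)C)=C\C[C@H]([C@H](C=C)CO[Si](C)(C)C(C)(C)C)O | intermediate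
21 | (2Z,5R,6R)-6-{[(tert-butyldimethylsilyl)oxy]methyl}-5-hydroxy-2-[(3E)-4-methyl-6-(2,6,6-trimethylcyclohex-1-en-1-yl)hex-3-en-1-yl]octa-2,7-dienal | O=C/C(CC/C=C(C)/CCC1=C(C)CCCC1(C)C)=C\C[C@H]([C@H](C=C)CO[Si](C)(C)C(C)(C)C)O | intermediate (not isolated)
22 | (6R)-6-[(2R)-1-[(tert-butyldimethylsilyl)oxy]but-3-en-2-yl]-3-[(3E)-4-methyl-6-(2,6,6-trimethylcyclohex-1-en-1-yl)hex-3-en-1-yl]-5,6-dihydro-2H-pyran-2-ol (anomer mixture) | CC1=C(CC/C(C)=C/CCC2=CC[C@H]([C@H](C=C)CO[Si](C)(C)C(C)(C)C)OC2O)C(C)(C)CCC1 | intermediate (not isolated)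
23 | (6R)-6-[(2R)-1-[(tert-butyldimethylsilyl)oxy]but-3-en-2-yl]-3-[(3E)-4-methyl-6-(2,6,6-trimethylcyclohex-1-en-1-yl)hex-3-en-1-yl]-5,6-dihydro-2H-pyran-2-one | CC1=C(CC/C(C)=C/CCC2=CC[C@H]([C@H](C=C)CO[Si](C)(C)C(C)(C)C)OC2=O)C(C)(C)CCC1 | intermediate
24 | B-alkyl-9-borabicyclo[3.3.1]nonane from anti-Markovnikov addition of 9-BBN to the vinyl group of 23 | CC1=C(CC/C(C)=C/CCC2=CC[C@H]([C@H](CCB3C4CCCC3CCC4)CO[Si](C)(C)C(C)(C)C)OC2=O)C(C)(C)CCC1 | intermediate (not isolated)
25 | (6R)-6-[(2R)-1-[(tert-butyldimethylsilyl)oxy]-4-hydroxybutan-2-yl]-3-[(3E)-4-methyl-6-(2,6,6-trimethylcyclohex-1-en-1-yl)hex-3-en-1-yl]-5,6-dihydro-2H-pyran-2-one | CC1=C(CC/C(C)=C/CCC2=CC[C@H]([C@H](CCO)CO[Si](C)(C)C(C)(C)C)OC2=O)C(C)(C)CCC1 | intermediate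
26 | (3R)-4-[(tert-butyldimethylsilyl)oxy]-3-[(2R)-5-[(3E)-4-methyl-6-(2,6,6-trimethylcyclohex-1-en-1-yl)hex-3-en-1-yl]-6-oxo-3,6-dihydro-2H-pyran-2-yl]butanoic acid | CC1=C(CC/C(C)=C/CCC2=CC[C@H]([C@H](CC(=O)O)CO[Si](C)(C)C(C)(C)C)OC2=O)C(C)(C)CCC1 | intermediate
27 | (3R)-4-hydroxy-3-[(2R)-5-[(3E)-4-methyl-6-(2,6,6-trimethylcyclohex-1-en-1-yl)hex-3-en-1-yl]-6-oxo-3,6-dihydro-2H-pyran-2-yl]butanoic acid | CC1=C(CC/C(C)=C/CCC2=CC[C@H]([C@H](CC(=O)O)CO)OC2=O)C(C)(C)CCC1 | intermediate (not isolated)
28 | (6R)-3-[(3E)-4-methyl-6-(2,6,6-trimethylcyclohex-1-en-1-yl)hex-3-en-1-yl]-6-[(3R)-5-oxooxolan-3-yl]-5,6-dihydro-2H-pyran-2-one (CNP0207009.2) | CC1=C(CC/C(C)=C/CCC2=CC[C@H]([C@H]3COC(=O)C3)OC2=O)C(C)(C)CCC1 | target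

**Count and risks**

Total step count: 14. Longest linear sequence: 10 steps (9 → 28 through steps 5–14); the Grignard branch (steps 1–4) joins at step 10.

Steps most likely to fail:

1. Step 10 (proposed new method). The chelated alkenylmagnesium may transfer its alkenyl group to the epoxide too slowly. Halide opening of the epoxide by magnesium bromide, base-induced isomerisation of the epoxide to an allylic alkoxide, or protonation of the alkenyl–metal bond could then take over. Incomplete carbomagnesiation would also leave alkyl Grignard that opens the epoxide itself. Fallback with known chemistry, setting out from 8 (with 17) and returning at 20: the same copper-catalysed carbomagnesiation is quenched with iodine to give (2Z)-3-iodo-2-[(3E)-4-methyl-6-(2,6,6-trimethylcyclohex-1-en-1-yl)hex-3-en-1-yl]prop-2-en-1-ol F1. The hydroxyl is protected with 4-methoxybenzyl trichloroacetimidate and catalytic acid to give the 4-methoxybenzyl ether of the iodo alcohol F2. Iodine–lithium exchange (t-BuLi, Et2O, −78 °C) and BF3·OEt2-assisted opening of epoxide 16 at its CH2 carbon give the 1-O-(4-methoxybenzyl) ether of the enediol F3. DDQ in wet CH2Cl2 then removes the benzylic ether to give 20.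

2. Step 5. cis-Allylic alcohols are epoxidised more slowly and with lower enantiofacial discrimination than trans ones. Because every later partner is achiral, any shortfall in enantiomeric purity is carried unchanged to the target, and partial attack at C3 in step 6 would cost further material. Fallback setting out from 9 and returning at 12: ozonolysis of 9 (O3, CH2Cl2, −78 °C; PPh3) gives 2-(benzyloxy)acetaldehyde F4, which can also be bought. An Evans syn-aldol with the boron dienolate of (4S)-4-benzyl-3-[(2E)-but-2-enoyl]-1,3-oxazolidin-2-one (Bu2BOTf, Et3N, CH2Cl2, −78 → 0 °C) gives (4S)-4-benzyl-3-[(2S,3S)-4-(benzyloxy)-2-ethenyl-3-hydroxybutanoyl]-1,3-oxazolidin-2-one F5, which can be freed of its diastereomers by chromatography or crystallisation. Reductive removal of the auxiliary (LiBH4, THF/MeOH, 0 °C) gives 12, bypassing both the epoxidation and the regiochemical question of the epoxide opening.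

3. Step 12. Hydride delivery from the borane to the conjugated lactone (carbonyl or conjugate reduction), or attack of the peroxide work-up on the lactone, may compete with hydroboration–oxidation of the vinyl group. Fallback setting out from 20 and returning at 25: the vinyl group is hydroborated before any lactone exists (9-BBN in excess because the two hydroxyls consume reagent; then NaOH/H2O2) to give (2Z,5R,6R)-6-{[(tert-butyldimethylsilyl)oxy]methyl}-2-[(3E)-4-methyl-6-(2,6,6-trimethylcyclohex-1-en-1-yl)hex-3-en-1-yl]oct-2-ene-1,5,8-triol F6. MnO2 then oxidises only the allylic alcohol and the derived lactol, leaving the saturated primary alcohol untouched, to give 25.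

**Further compounds**

F1 | step 10 | (2Z)-3-iodo-2-[(3E)-4-methyl-6-(2,6,6-trimethylcyclohex-1-en-1-yl)hex-3-en-1-yl]prop-2-en-1-ol | OC/C(CC/C=C(C)/CCC1=C(C)CCCC1(C)C)=C\I
F2 | step 10 | 1-({[(2Z)-3-iodo-2-[(3E)-4-methyl-6-(2,6,6-trimethylcyclohex-1-en-1-yl)hex-3-en-1-yl]prop-2-en-1-yl]oxy}methyl)-4-methoxybenzene | COc1ccc(COC/C(CC/C=C(C)/CCC2=C(C)CCCC2(C)C)=C\I)cc1
F3 | step 10 | (2Z,5R,6R)-6-{[(tert-butyldimethylsilyl)oxy]methyl}-1-[(4-methoxybenzyl)oxy]-2-[(3E)-4-methyl-6-(2,6,6-trimethylcyclohex-1-en-1-yl)hex-3-en-1-yl]octa-2,7-dien-5-ol | COc1ccc(COC/C(CC/C=C(C)/CCC2=C(C)CCCC2(C)C)=C\C[C@H]([C@H](C=C)CO[Si](C)(C)C(C)(C)C)O)cc1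
F4 | step 5 | 2-(benzyloxy)acetaldehyde | O=CCOCc1ccccc1
F5 | step 5 | (4S)-4-benzyl-3-[(2S,3S)-4-(benzyloxy)-2-ethenyl-3-hydroxybutanoyl]-1,3-oxazolidin-2-one | c1ccccc1COC[C@@H](O)[C@H](C=C)C(=O)N2C(=O)OC[C@@H]2Cc3ccccc3
F6 | step 12 | (2Z,5R,6R)-6-{[(tert-butyldimethylsilyl)oxy]methyl}-2-[(3E)-4-methyl-6-(2,6,6-trimethylcyclohex-1-en-1-yl)hex-3-en-1-yl]oct-2-ene-1,5,8-triol | OC/C(CC/C=C(C)/CCC1=C(C)CCCC1(C)C)=C\C[C@H]([C@H](CCO)CO[Si](C)(C)C(C)(C)C)O
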